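The constants of this chemistry are not given, so the first one has to be read off the runs.

| flask | starting material | reagent | free catalyst | remark |
|---|---|---|---|---|
| dusk | 0.15 M | 0.11 M | 5.5 mM | run made earlier |
| spring | 0.24 M | 0.11 M | 5.5 mM | run made earlier |
| midnight | 0.11 M | 0.22 M | 5.5 mM | run made earlier |
| flask | 0.11 M | 0.110 M | 5.5 mM |  |

- dusk (time / h: target / %): 0.500: 5; 1.00: 12; 2.50: 16; 6.00: 17
- spring (time / h: target / %): 1.50: 11; 3.00: 18; 5.00: 17; 6.00: 13
- midnight (time / h: target / %): 0.833: 22; 2.00: 26; 4.00: 25; 6.00: 22

(scatter of a reading: 2 percentage points)

- what was read earlier has a scatter of 2 percentage points, one standard deviation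
- what has left starting material counts as converted, also if it is not yet product

* apparent order in reagent when 50% of the starting material are converted (percent change of the rate of making target for one percent more reagent charged)

What do the runs show? They stall. Dusk stands at 17%, about 0.0255 M of target, less than the reagent charged, so if each target takes one reagent, I read this as a dying catalyst and not as lack of reagent.

How do you put a number on that? Work with what is left, not with what is made. Suppose each hour takes the same share of the working catalyst (first-order loss), and target is made in step with that catalyst. Then the fraction of the final target still to come falls exponentially. In dusk, 5 percentage points are still to come at 1.00 h, and the logarithm of that fraction per hour gives the survival constant 1.22 h⁻¹.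

Where is it weak? It is a reading, taken from the two dusk readings at 1.00 h and 6.00 h, each with a scatter of 2 points. Midnight also runs ahead of it: at 0.833 h the constant leaves 36.2% to come, and the readings leave 12.0%.

And the order? If the clock is shared and 50% conversion falls at the same moment with either reagent charge, the rate there is plateau times constant times fraction left, so rates go as plateaus. Dusk and spring reach 17% and 18%, so I expect 17% here. Midnight is this flask with twice the reagent and reads 25% at 4.00 h, so my order is 0.556, a reading.

The forecast says 1.1, higher than mine, with consumption of reagent “pushing the order above the initial value”.

The flask gives 0.68.

    reagent + catalyst intermediate → free catalyst + target (k = 0.0950 L mol⁻¹ s⁻¹)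
    free catalyst + open intermediate ⇌ catalyst intermediate (K = 15.0 L mol⁻¹, k = 0.780 L mol⁻¹ s⁻¹)
    free catalyst → spent catalyst (k = 4.10 × 10⁻⁴ s⁻¹)
    open intermediate → side product (k = 4.20 × 10⁻⁴ s⁻¹)
    starting material + free catalyst → free catalyst + open intermediate (k = 0.0630 L mol⁻¹ s⁻¹)

At 0.600 h the survival constant, a reading from dusk, reckons 48.1% of the catalyst charged as still working in this flask, where free catalyst and catalyst intermediate together hold 46.8%. In midnight at 2.00 h it reckons 2.18% of the starting material charged as target still to come, and the later readings are 25% and 22%. In this flask, each catalyst intermediate falls back at 187 h⁻¹ and goes on with reagent as charged at 38 h⁻¹, slower. When 50% of the starting material is converted in this flask, catalyst intermediate is 2.09% of the catalyst and spent catalyst 82.0%.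

(All runs come from a simulation on assumed constants, and the scatter is random.)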